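## Analysis of the target

Target 29 is a 15-norlabdane (labdane numbering throughout). It is a trans-fused decalin (ring A: C1–C5, C10; ring B: C5–C10) with a gem-dimethyl group on C4 and an angular methyl group on C10 (C20). A C7=C8 double bond is conjugated to a carboxylic acid (C17) on C8, and C9 carries a four-carbon chain C11–C14 with a methyl branch at C13 (C16) that ends in an isobutyrate ester.

The three ring stereocentres are contiguous. 5α-H and 10β-CH3 define the trans fusion (5S,10S), and the C9 chain is β, cis to the C10 methyl group (9R). The fourth stereocentre, C13 (R), is separated from the ring by two methylene groups and cannot be controlled from it.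

Two quaternary carbons, C4 and C10, sit 1,3 to each other on ring A; C10 is stereogenic and flanked by C5 and C9. The C9 hydrogen is allylic and γ to the carboxyl group, so base can epimerise C9 or move the alkene. The primary isobutyrate does not survive organometallic reagents, hydrides or dissolving metals, so the ester and the unsaturated acid belong at the end.

The difficulties are the congested C4–C5–C10 region with its absolute configuration, the attachment of the chain to C9 next to a quaternary carbon, the regiodefined C7=C8 alkene and the oxidation level of C17.

The strategy rests on one mapping. Ring B (C5–C10), the one-carbon substituent on C8 (C17), the C5 stereocentre and C4 with both its methyl groups are together the ten carbons of (R)-carvone 1. Its carbonyl carbon is C9, its enone alkene is C7=C8, its ring methyl is C17 and its isopropenyl carbon is C4.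

## Retrosynthetic reasoning

**C17 oxidation level.** The carboxyl carbon of 29 is traced back to the allylic methyl group of ester 26, through enal 28 and allylic alcohol 27. No C–C bond is cut. The oxidation is left to the end because C17 is the ring methyl of 1, and a conjugated acid or aldehyde with an epimerisable γ-carbon (C9) would not survive the carbanion and electron-transfer steps before it. The forward reactions must pick C17 among three allylic positions (C6, C9, C17) and then oxidise aldehyde to acid without touching the alkene.

**Ester, protecting group and sulfone.** Cutting the ester C–O bond of 26 gives alcohol 24 and isobutyryl chloride 25. Alcohol 24 is silyl ether 23 without its protecting group, and 23 is sulfone 22 without the phenylsulfonyl group on C2. The ester is cut here because it cannot pass through the earlier steps. The sulfone is removed only after the last carbonyl group has gone, because electron-transfer desulfonylation would also reduce an enone.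

**C9–H.** The C9–H bond of 22 is disconnected to the tertiary allylic carbonate 21, made from alcohol 19. This turns the C9 stereocentre into a question of hydride delivery to the allyl unit C7–C8–C9. Palladium-catalysed formate hydrogenolysis transfers hydride to the more substituted terminus on the face opposite the leaving group. A 9β-carbonate should therefore give 9α-H and keep the alkene at C7=C8, so C9 and the alkene position both derive from one carbinol centre.

**C9–C11.** Cutting C9–C11 of 19 separates decalin enone 11 from the side-chain nucleophile 18, made from iodide 16 via 17. C9 is the carbonyl carbon of 1, so this is the natural convergent join, and it leaves C13 in a small fragment from the chiral pool. Iodide 16 goes back through alcohol 15 and Grignard reagent 14 to silyl ether 13 and bromo alcohol 12, with formaldehyde 6 supplying C11. The nucleophile must add 1,2 to a hindered enone from the α-face without deprotonating the sulfone.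

**C3–C4 (key disconnection).** Cutting C3–C4 of 11 opens ring A to cyclohexenone 10, which carries the isopropenyl group on C5 and a 2-(phenylsulfonyl)allyl group on C10. C4 is a quaternary carbon that can be generated as a tertiary radical from the isopropenyl group by hydrogen-atom transfer. A cationic closure would risk rearrangement, and a polar closure has no suitable nucleophile. The sulfone directs the radical to C3 and is removed afterwards. The cut returns the whole carbon skeleton of 1 and makes the trans fusion a consequence of the C5/C10 relationship in 10.

**C10–C1 and C10–C20.** Ketone 10 is cut at the two exocyclic bonds of C10. C10–C1 leads to enolate 9 of methyl ketone 4 and allylic bromide 8. C10–C20 leads to dienolate 3 of 1 and iodomethane 2. The order matters: the second electrophile enters anti to the isopropenyl group, so methyl first and sulfonylallyl second gives the C10 configuration of the target. Bromide 8 goes back to alcohol 7 and then to phenyl vinyl sulfone 5 and formaldehyde 6, which places sulfur on the central carbon of the allyl unit.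

## Alternatives that were turned down

**Alternative 1:** The disconnection cuts C10–C20 and C9–C11 on a ready-made ring B, an achiral 3-substituted cyclohexenone that already holds the C1–C4 homoprenyl arm. Forward, Me3Al under a chiral Cu(OTf)2/phosphoramidite catalyst would deliver methyl to C10. The enolate would then be alkylated at C9 by an (E)-allylic bromide bringing C11–C14, giving cyclohexanone A1. No ring closes.
- For: C10 is created catalytically from achiral material and two C–C bonds form in one flask. The C8 ketone of A1 could later become the C7=C8–CO2H unit by enol triflate carbonylation. On C17 this is stronger than the chosen route, which needs a late C–H oxidation.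
- Against: ring A is still open. Its closing bond, C4–C5, must be made at a carbon that the C8 carbonyl does not activate, so C5 and the trans fusion need further redox and cyclisation chemistry. Aluminium enolates are poor nucleophiles, and face selectivity at C9 rests on the small difference between methyl and a primary alkyl chain on C10. C13 would still need an asymmetric hydrogenation of the C12=C13 alkene next to a second trisubstituted alkene.
- Comparison: the chosen strategy has no catalytic asymmetric step. It takes C5, and through it C10, from 1, closes ring A in the step that builds C4, and takes C13 from the chiral pool.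

**Alternative 2:** Both rings are disconnected at C4–C5 and C9–C10, back to an acyclic trienol that already holds C13. Forward, a squalene–hopene cyclase variant (a protonating, class 2 terpene cyclase) would protonate C3. The cation cascade would close rings A and B, and loss of H-7 from the C8 cation would give A2, (13R)-15-norlabd-7-en-14-ol, identical with 24.
- For: one step makes two rings, both quaternary carbons and all three ring stereocentres, with the trans fusion set by the chair–chair fold. The substrate is a few steps from a sesquiterpenoid allylic halide and a three-carbon chiral piece, and A2 is three steps from 29. In step count this alternative is clearly stronger.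
- Against: the C8 cation can lose a proton from C7, C9 or C17 or capture water. Which happens, and whether the truncated, branched substrate folds productively at all, is decided by the active site of an enzyme variant and cannot be argued from the substrate. Acid-promoted chemical versions of such cyclisations typically give alkene isomers and partly cyclised material. The route would depend on finding or engineering a specific protein.
- Comparison: the chosen strategy is longer, but each bond and stereocentre follows from a reagent-level argument, and the alkene position is inherited from the enone of 1.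

**Alternative 3:** The decalin is disconnected at C5–C10 and C8–C9 by a retro-Diels–Alder reaction to an open-chain trienimide with an oxazolidinone auxiliary on the C11 carbonyl. Forward, chelation by Me2AlCl and endo [4+2] cycloaddition would close both rings and give adduct A3, with the C11 acyl group on C9, a silyloxymethyl group (C17) on C8 and a C6=C7 alkene.
- For: both rings and C5, C9 and C10 arise in one auxiliary-controlled step. C17 is oxygenated from the outset, and the alkene could be moved into conjugation once C17 is a carbonyl group. On ring formation per step and on C17 it is stronger.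
- Against: the dienophile is β,β-disubstituted because it must deliver quaternary C10, the diene terminus C5 is attached to quaternary C4, and the tether closes a six-membered ring. Each feature lowers the rate and the endo/exo and facial selectivity of an intramolecular Diels–Alder reaction. The geometrically defined triene needs a long linear sequence. Afterwards the auxiliary must be removed, C11 extended by three carbons with a separate answer for C13, the new C8 stereocentre destroyed and the alkene migrated.
- Comparison: the chosen strategy reaches its cyclisation substrate in three main-line steps from 1, forms the congested C3–C4 bond by radical chemistry, which is less sensitive to crowding at a quaternary carbon, and attaches the complete side chain in one step.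

Key step: step 5

Assumption: C6 of 4 and C2 of 11 and 19–22 arise as epimer mixtures and are carried as such, because steps 4 and 12 erase these centres.

Remark: bromide 8 needs sulfur on the central allyl carbon; bromination–elimination of an allyl sulfone would place it on C1, so 8 is built from phenyl vinyl sulfone.

Convention: compounds that supply carbon to 29 are numbered as starting materials; other reagents stand on the reagent lines.

## Route

Step 1
Reactants: 1 (R)-carvone; 2 iodomethane
Product: 4 (5R)-2,6-dimethyl-5-(prop-1-en-2-yl)cyclohex-2-en-1-one (C6 epimers), via lithium dienolate 3 (not isolated)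
Conditions: LiN(iPr)2 (LDA), THF, −78 °C; MeI, −78 → 0 °C
Reagents that add atoms: none
Why: Kinetic deprotonation at the α′ carbon (carvone C6, the future C10) gives the cross-conjugated dienolate 3, which is methylated by SN2 (enolate alkylation). C5 is untouched, and the new centre is planarised again in step 4.

Step 2
Reactants: 5 phenyl vinyl sulfone; 6 formaldehyde
Product: 7 2-(phenylsulfonyl)prop-2-en-1-ol
Conditions: DABCO (cat.), aq. HCHO, THF, rt
Reagents that add atoms: none
Why: Baylis–Hillman reaction: DABCO adds to the vinyl sulfone, the α-sulfonyl carbanion adds to formaldehyde and the amine is expelled. The hydroxymethyl group ends on the sulfone-bearing carbon.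

Step 3
Reactants: 7 2-(phenylsulfonyl)prop-2-en-1-ol
Product: 8 3-bromo-2-(phenylsulfonyl)prop-1-ene
Conditions: PBr3, Et2O, 0 °C
Reagents that add atoms: phosphorus tribromide, BrP(Br)Br
Why: Conversion of a primary allylic alcohol into the bromide via its phosphite ester (SN2). Allylic transposition would return the same compound, because the two CH2 termini are equivalent.

Step 4
Reactants: 4 (5R)-2,6-dimethyl-5-(prop-1-en-2-yl)cyclohex-2-en-1-one; 8 3-bromo-2-(phenylsulfonyl)prop-1-ene
Product: 10 (5S,6S)-2,6-dimethyl-6-[2-(phenylsulfonyl)prop-2-en-1-yl]-5-(prop-1-en-2-yl)cyclohex-2-en-1-one, via lithium enolate 9 (not isolated)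
Conditions: LiN(iPr)2 (LDA), THF, −78 → −20 °C; cannulated into 8 (excess), THF–DMPU, −78 °C
Reagents that add atoms: none
Why: Deprotonation of the remaining α′ hydrogen gives the fully substituted enolate 9, which is C-alkylated by the allylic bromide (SN2 or addition–elimination, both giving the same product). The electrophile should enter anti to the neighbouring isopropenyl group (diastereoselective enolate alkylation), which sets quaternary C10 with methyl cis and the sulfonylallyl arm trans to the isopropenyl group.

Step 5
Reactants: 10 (5S,6S)-2,6-dimethyl-6-[2-(phenylsulfonyl)prop-2-en-1-yl]-5-(prop-1-en-2-yl)cyclohex-2-en-1-one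
Product: 11 (4aS,8aS)-2,5,5,8a-tetramethyl-7-(phenylsulfonyl)-4a,5,6,7,8,8a-hexahydronaphthalen-1(4H)-one (C7 epimers; labdane C2)
Conditions: Fe(acac)3 (0.5 equiv), PhSiH3 (2.5 equiv), EtOH–HOCH2CH2OH (5:1), 60 °C, dilute
Reagents that add atoms: none
Why: The iron hydride formed from Fe(acac)3 and PhSiH3 transfers a hydrogen atom to the terminal CH2 of the electron-rich isopropenyl group, making that carbon the second C4 methyl group and leaving a nucleophilic tertiary radical at C4. The closest known reaction type is the Fe(acac)3/PhSiH3 reductive coupling of 1,1-disubstituted alkenes with electron-poor alkenes (hydrogen-atom-transfer Giese reaction), used here intramolecularly. Ring A closes by 6-endo-trig attack of the C4 radical on the unsubstituted terminus of the vinyl sulfone (C3), the polarity-matched and open position; 5-exo attack at the sulfonyl-bearing carbon would leave an unstabilised primary radical. The α-sulfonyl radical at C2 is reduced by divalent iron to the carbanion and protonated by ethanol, which returns trivalent iron. No stereocentre of the target is created: C5 and C10 are in place, and because the two reacting arms are trans-diequatorial on the cyclohexenone the new ring can only be trans-fused; C2 forms as an epimer mixture erased in step 12. The step needs hydrogen-atom transfer to the isopropenyl group in preference to the vinyl sulfone and the enone, which the higher electron density of the unactivated alkene should secure. It also needs cyclisation to outrun reduction of the tertiary radical, which the chair-like six-membered transition state and the activated acceptor favour. The enone cannot intercept the radical, since attack at C7 or C8 would form a four-membered or bridged ring.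

Step 6
Reactants: 12 (S)-3-bromo-2-methylpropan-1-ol
Product: 13 (S)-(3-bromo-2-methylpropoxy)(tert-butyl)dimethylsilane
Conditions: TBSCl, imidazole, CH2Cl2, 0 °C → rt
Reagents that add atoms: tert-butyldimethylsilyl chloride, CC(C)(C)[Si](C)(C)Cl
Why: Imidazole-promoted silylation of the primary alcohol. The TBS ether should survive Grignard, organolithium and organocerium chemistry, the palladium step and sodium amalgam.

Step 7
Reactants: 13 (S)-(3-bromo-2-methylpropoxy)(tert-butyl)dimethylsilane; 6 formaldehyde (as dry paraformaldehyde)
Product: 15 (R)-4-(tert-butyldimethylsilyloxy)-3-methylbutan-1-ol, via Grignard reagent 14 (not isolated)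
Conditions: Mg, BrCH2CH2Br (cat.), THF, 40 °C; (CH2O)n, 0 °C → rt; aq. NH4Cl
Reagents that add atoms: none
Why: Grignard formation and hydroxymethylation with formaldehyde add the carbon that becomes C11. The stereocentre takes no part; its descriptor changes from S to R only because the CIP priorities change.

Step 8
Reactants: 15 (R)-4-(tert-butyldimethylsilyloxy)-3-methylbutan-1-ol
Product: 16 (R)-tert-butyl(4-iodo-2-methylbutoxy)dimethylsilane
Conditions: I2, PPh3, imidazole, CH2Cl2, 0 °C → rt
Reagents that add atoms: iodine, II
Why: Appel-type iodination of the primary alcohol (alkoxyphosphonium iodide, SN2). The neutral conditions leave the silyl ether intact.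

Step 9
Reactants: 16 (R)-tert-butyl(4-iodo-2-methylbutoxy)dimethylsilane; 11 (4aS,8aS)-2,5,5,8a-tetramethyl-7-(phenylsulfonyl)-4a,5,6,7,8,8a-hexahydronaphthalen-1(4H)-one
Product: 19 (13R)-14-(tert-butyldimethylsilyloxy)-2-(phenylsulfonyl)-15-norlabd-7-en-9β-ol (C11 chain on the α-face of C9; C2 epimers), via alkyllithium 17 (not isolated), via organocerium reagent 18 (not isolated)
Conditions: t-BuLi (2 equiv per 16), Et2O, −78 °C; anhydrous CeCl3, THF, −78 °C; 11, −78 → −40 °C; aq. NH4Cl
Reagents that add atoms: none
Why: Iodine–lithium exchange gives 17 and transmetalation gives the weakly basic organocerium reagent 18, which should add 1,2 to the hindered enone carbonyl without removing the α-sulfonyl or γ-hydrogens. Attack is expected on the α-face, anti to the axial C10 methyl group on the adjacent carbon, giving the 9β-carbinol (substrate control); C13 is carried unchanged.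

Step 10
Reactants: 19 (13R)-14-(tert-butyldimethylsilyloxy)-2-(phenylsulfonyl)-15-norlabd-7-en-9β-ol
Product: 21 methyl (13R)-14-(tert-butyldimethylsilyloxy)-2-(phenylsulfonyl)-15-norlabd-7-en-9β-yl carbonate (C11 chain 9α; C2 epimers), via lithium alkoxide 20 (not isolated)
Conditions: LiN(SiMe3)2 (1 equiv), THF, −78 °C; ClCO2Me, −78 → 0 °C
Reagents that add atoms: methyl chloroformate, COC(=O)Cl
Why: One equivalent of base removes the hydroxyl proton, by far the fastest deprotonation. Alkoxide 20 is acylated by the chloroformate (carbonate formation) without change at any stereocentre.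

Step 11
Reactants: 21 methyl (13R)-14-(tert-butyldimethylsilyloxy)-2-(phenylsulfonyl)-15-norlabd-7-en-9β-yl carbonate
Product: 22 (13R)-14-(tert-butyldimethylsilyloxy)-2-(phenylsulfonyl)-15-norlabd-7-ene (C2 epimers)
Conditions: Pd(OAc)2 (cat.), n-Bu3P (cat.), HCO2H, Et3N, THF, rt → 40 °C
Reagents that add atoms: none
Why: Tsuji–Mandai-type formate hydrogenolysis: zerovalent palladium ionises the β-carbonate with inversion and sits on the α-face of the C7–C8–C9 allyl unit. The formate complex, bound through the less hindered C7 terminus, loses CO2 and delivers hydride internally to the more substituted terminus C9 on the palladium face. This should give 9α-H and the β side chain with the alkene kept at C7=C8; n-Bu3P is chosen because it favours hydride transfer over diene-forming elimination.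

Step 12
Reactants: 22 (13R)-14-(tert-butyldimethylsilyloxy)-2-(phenylsulfonyl)-15-norlabd-7-ene
Product: 23 (13R)-14-(tert-butyldimethylsilyloxy)-15-norlabd-7-ene
Conditions: Na(Hg), Na2HPO4, MeOH–THF, −20 °C → rt
Reagents that add atoms: none
Why: Reductive desulfonylation by electron transfer cleaves the C2–S bond to sulfinate and, after a second electron and protonation, a CH2 group. The isolated trisubstituted alkene and the silyl ether are inert, and the C2 epimer mixture disappears.

Step 13
Reactants: 23 (13R)-14-(tert-butyldimethylsilyloxy)-15-norlabd-7-ene
Product: 24 (13R)-15-norlabd-7-en-14-ol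
Conditions: Bu4NF, THF, rt
Reagents that add atoms: none
Why: Fluoride-induced cleavage of the silyl ether; nothing else in 23 reacts with fluoride.

Step 14
Reactants: 24 (13R)-15-norlabd-7-en-14-ol; 25 isobutyryl chloride
Product: 26 (13R)-15-norlabd-7-en-14-yl 2-methylpropanoate
Conditions: pyridine, DMAP (cat.), CH2Cl2, 0 °C → rt
Reagents that add atoms: none
Why: Acylation of the primary alcohol under nucleophilic catalysis by DMAP. The ester is introduced only now because it would not survive the organometallic and reductive steps.

Step 15
Reactants: 26 (13R)-15-norlabd-7-en-14-yl 2-methylpropanoate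
Product: 28 (13R)-17-oxo-15-norlabd-7-en-14-yl 2-methylpropanoate, via allylic alcohol 27 (not isolated)
Conditions: SeO2, 1,4-dioxane, 80 °C
Reagents that add atoms: selenium dioxide, O=[Se]=O
Why: Allylic oxidation with SeO2 (ene reaction, then 2,3-sigmatropic shift of the allylseleninic acid) brings oxygen to C17 and returns the alkene to C7=C8; alcohol 27 is oxidised on to the enal under the same conditions. The C17 methyl group on the disubstituted alkene carbon should react before the shielded C9 methine and the C6 methylene on the monosubstituted end.

Step 16
Reactants: 28 (13R)-17-oxo-15-norlabd-7-en-14-yl 2-methylpropanoate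
Product: 29 (13R)-14-(2-methylpropanoyloxy)-15-norlabd-7-en-17-oic acid
Conditions: NaClO2, NaH2PO4, 2-methylbut-2-ene, t-BuOH–H2O, rt
Reagents that add atoms: sodium chlorite, [Na+].[O-]Cl=O
Why: Pinnick oxidation of the conjugated aldehyde by chlorous acid. 2-Methylbut-2-ene removes hypochlorous acid, so the alkene, the allylic C9–H and the isobutyrate are left alone, and the buffered pH should not epimerise C9.

## Compound list

1 | (R)-carvone, (5R)-2-methyl-5-(prop-1-en-2-yl)cyclohex-2-en-1-one | CC(=C)[C@@H]1CC=C(C)C(=O)C1 | starting material
2 | iodomethane | CI | starting material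
3 | lithium (3R)-6-methyl-3-(prop-1-en-2-yl)cyclohexa-1,5-dien-1-olate (dienolate of 1) | [Li]OC1=C[C@H](C(C)=C)CC=C1C | intermediate
4 | (5R)-2,6-dimethyl-5-(prop-1-en-2-yl)cyclohex-2-en-1-one, C6 epimers | CC1=CC[C@@H](C(C)=C)C(C)C1=O | intermediate
5 | phenyl vinyl sulfone | C=CS(=O)(=O)c1ccccc1 | starting material
6 | formaldehyde | C=O | starting material
7 | 2-(phenylsulfonyl)prop-2-en-1-ol | OCC(=C)S(=O)(=O)c1ccccc1 | intermediate
8 | 3-bromo-2-(phenylsulfonyl)prop-1-ene | BrCC(=C)S(=O)(=O)c1ccccc1 | intermediate
9 | lithium (3S)-2,6-dimethyl-3-(prop-1-en-2-yl)cyclohexa-1,5-dien-1-olate (enolate of 4) | [Li]OC1=C(C)[C@H](C(C)=C)CC=C1C | intermediate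
10 | (5S,6S)-2,6-dimethyl-6-[2-(phenylsulfonyl)prop-2-en-1-yl]-5-(prop-1-en-2-yl)cyclohex-2-en-1-one | O=C1C(C)=CC[C@@H](C(C)=C)[C@]1(C)CC(=C)S(=O)(=O)c2ccccc2 | intermediate
11 | (4aS,8aS)-2,5,5,8a-tetramethyl-7-(phenylsulfonyl)-4a,5,6,7,8,8a-hexahydronaphthalen-1(4H)-one, epimers at the sulfonyl carbon (labdane C2) | O=C1C(C)=CC[C@H]2C(C)(C)CC(S(=O)(=O)c3ccccc3)C[C@]12C | intermediate
12 | (S)-3-bromo-2-methylpropan-1-ol | OC[C@H](C)CBr | starting material
13 | (S)-(3-bromo-2-methylpropoxy)(tert-butyl)dimethylsilane | CC(C)(C)[Si](C)(C)OC[C@H](C)CBr | intermediate
14 | [(S)-3-(tert-butyldimethylsilyloxy)-2-methylpropyl]magnesium bromide | CC(C)(C)[Si](C)(C)OC[C@H](C)C[Mg]Br | intermediate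
15 | (R)-4-(tert-butyldimethylsilyloxy)-3-methylbutan-1-ol | CC(C)(C)[Si](C)(C)OC[C@H](C)CCO | intermediate
16 | (R)-tert-butyl(4-iodo-2-methylbutoxy)dimethylsilane | CC(C)(C)[Si](C)(C)OC[C@H](C)CCI | intermediate
17 | [(R)-4-(tert-butyldimethylsilyloxy)-3-methylbutyl]lithium | CC(C)(C)[Si](C)(C)OC[C@H](C)CC[Li] | intermediate
18 | dichloro[(R)-4-(tert-butyldimethylsilyloxy)-3-methylbutyl]cerium | CC(C)(C)[Si](C)(C)OC[C@H](C)CC[Ce](Cl)Cl | intermediate
19 | (13R)-14-(tert-butyldimethylsilyloxy)-2-(phenylsulfonyl)-15-norlabd-7-en-9β-ol, OH cis to the C10 methyl, C11 chain 9α, C2 epimers | CC(C)(C)[Si](C)(C)OC[C@H](C)CC[C@]1(O)C(C)=CC[C@H]2C(C)(C)CC(S(=O)(=O)c3ccccc3)C[C@]12C | intermediate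
20 | lithium alkoxide of 19 | CC(C)(C)[Si](C)(C)OC[C@H](C)CC[C@]1(O[Li])C(C)=CC[C@H]2C(C)(C)CC(S(=O)(=O)c3ccccc3)C[C@]12C | intermediate
21 | methyl (13R)-14-(tert-butyldimethylsilyloxy)-2-(phenylsulfonyl)-15-norlabd-7-en-9β-yl carbonate, C11 chain 9α, C2 epimers | CC(C)(C)[Si](C)(C)OC[C@H](C)CC[C@]1(OC(=O)OC)C(C)=CC[C@H]2C(C)(C)CC(S(=O)(=O)c3ccccc3)C[C@]12C | intermediate
22 | (13R)-14-(tert-butyldimethylsilyloxy)-2-(phenylsulfonyl)-15-norlabd-7-ene, 5α-H, 9α-H, 10β-CH3, C2 epimers | CC(C)(C)[Si](C)(C)OC[C@H](C)CC[C@H]1C(C)=CC[C@H]2C(C)(C)CC(S(=O)(=O)c3ccccc3)C[C@]12C | intermediate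
23 | (13R)-14-(tert-butyldimethylsilyloxy)-15-norlabd-7-ene | CC(C)(C)[Si](C)(C)OC[C@H](C)CC[C@H]1C(C)=CC[C@H]2C(C)(C)CCC[C@]12C | intermediate
24 | (13R)-15-norlabd-7-en-14-ol | OC[C@H](C)CC[C@H]1C(C)=CC[C@H]2C(C)(C)CCC[C@]12C | intermediate
25 | isobutyryl chloride (2-methylpropanoyl chloride) | CC(C)C(=O)Cl | starting material
26 | (13R)-15-norlabd-7-en-14-yl 2-methylpropanoate | CC(C)C(=O)OC[C@H](C)CC[C@H]1C(C)=CC[C@H]2C(C)(C)CCC[C@]12C | intermediate
27 | (13R)-17-hydroxy-15-norlabd-7-en-14-yl 2-methylpropanoate | CC(C)C(=O)OC[C@H](C)CC[C@H]1C(CO)=CC[C@H]2C(C)(C)CCC[C@]12C | intermediate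
28 | (13R)-17-oxo-15-norlabd-7-en-14-yl 2-methylpropanoate | CC(C)C(=O)OC[C@H](C)CC[C@H]1C(C=O)=CC[C@H]2C(C)(C)CCC[C@]12C | intermediate
29 | (13R)-14-(2-methylpropanoyloxy)-15-norlabd-7-en-17-oic acid, (1R,4aS,8aS)-5,5,8a-trimethyl-1-[(3R)-3-methyl-4-(2-methylpropanoyloxy)butyl]-1,4,4a,5,6,7,8,8a-octahydronaphthalene-2-carboxylic acid | CC(C)C(=O)OC[C@H](C)CC[C@H]1C(C(=O)O)=CC[C@H]2C(C)(C)CCC[C@]12C | target

## Step count and least certain steps

Total step count: 16. Longest linear sequence: 12 steps (from 5: steps 2, 3, 4, 5, 9–16); 11 steps from 1 or from 12.

**Step 5 (key step).** The most likely failure is hydrogen-atom transfer to the vinyl sulfone instead of the isopropenyl group, or reduction of the C4 radical before ring closure. The iron hydride is only moderately selective between two 1,1-disubstituted alkenes, and the closure must join a quaternary carbon to C3 in a ring with a syn-axial methyl pair. The fallback sets out from 10. Markovnikov addition of HBr (HBr in AcOH, CH2Cl2, 0 °C) gives the tertiary bromide F1. Bu3SnH and AIBN in dilute benzene at 80 °C abstract the bromine, which generates the C4 radical regiospecifically; 6-endo closure and hydrogen transfer from tin return the route at 11.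

**Step 4.** O-alkylation, insufficient face selectivity at the fully substituted enolate, or conjugate addition of enolate 9 or of diisopropylamine to the vinyl sulfone may erode the step, because electrophile and product are both Michael acceptors. The fallback sets out from 4. The same enolate is alkylated with 2,3-dibromopropene, which has no acceptor character, to give the 2-bromoallyl ketone F2. Coupling with PhSO2Na under CuI/N,N′-dimethylethylenediamine catalysis in DMSO at 100 °C turns the vinyl bromide into the vinyl sulfone and returns the route at 10.

**Step 9.** Deprotonation at C2 (α to the sulfone) or at C6 (γ to the enone) may compete with addition, and attack from the β-face would give the wrong carbinol. The fallback removes the sulfone first and sets out from 11. Reduction with NaBH4/CeCl3·7H2O gives the allylic alcohol F3. Na(Hg)/Na2HPO4 cleaves the sulfone to give the desulfonylated allylic alcohol F4, and MnO2 re-oxidises it to the enone F5. Alkyllithium 17 then adds without an acidic sulfone present, and quenching the mixture with ClCO2Me gives the carbonate F6. The conditions of step 11 lead to 23, where the route is rejoined. If face selectivity is the problem, the fallback for step 11 applies, since it does not depend on the carbinol configuration.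

**Step 11.** β-Hydride elimination from the allylpalladium intermediate to dienes, or hydride transfer to C7 giving the tetrasubstituted alkene, may compete, because C9 is fully substituted and next to quaternary C10. The fallback sets out from 19 (either C9 epimer). Oxidative 1,3-transposition with pyridinium chlorochromate, [C5H5NH][CrO3Cl], gives the transposed enone F7. Li in NH3/THF reduces the enone, with protonation of C9 from the α-face, and cleaves the sulfone in the same operation. Trapping the regiodefined C7 enolate with PhNTf2 gives the enol triflate F8. Pd(OAc)2/PPh3 with HCO2H and Bu3N in DMF replaces the triflate by hydrogen and returns the route at 23.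

**Step 15.** Oxidation at C9 or C6, further hydroxylation of the enal at C9, or epimerisation of C9 under the hot acidic conditions may occur. The fallback sets out from 26. mCPBA gives the 7α,8α-epoxide F9. Cp2TiCl (from Cp2TiCl2 and Zn) opens it at C8, and β-hydride elimination gives the exocyclic allylic alcohol F10. PBr3 converts it with allylic transposition into the primary allylic bromide F11. Kornblum-type oxidation with N-methylmorpholine N-oxide in MeCN returns the route at 28.

## Further compounds

F1 | step 5 | (5R,6S)-5-(2-bromopropan-2-yl)-2,6-dimethyl-6-[2-(phenylsulfonyl)prop-2-en-1-yl]cyclohex-2-en-1-one | O=C1C(C)=CC[C@@H](C(C)(C)Br)[C@]1(C)CC(=C)S(=O)(=O)c2ccccc2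
F2 | step 4 | (5S,6S)-6-(2-bromoprop-2-en-1-yl)-2,6-dimethyl-5-(prop-1-en-2-yl)cyclohex-2-en-1-one | O=C1C(C)=CC[C@@H](C(C)=C)[C@]1(C)CC(Br)=C
F3 | step 9 | allylic alcohol from 11, 9β-OH expected, C2 epimers | O[C@H]1C(C)=CC[C@H]2C(C)(C)CC(S(=O)(=O)c3ccccc3)C[C@]12C
F4 | step 9 | desulfonylated allylic alcohol, 2,5,5,8a-tetramethyl-1,4,4a,5,6,7,8,8a-octahydronaphthalen-1-ol | O[C@H]1C(C)=CC[C@H]2C(C)(C)CCC[C@]12C
F5 | step 9 | (4aS,8aS)-2,5,5,8a-tetramethyl-4a,5,6,7,8,8a-hexahydronaphthalen-1(4H)-one | O=C1C(C)=CC[C@H]2C(C)(C)CCC[C@]12C
F6 | step 9 | methyl (13R)-14-(tert-butyldimethylsilyloxy)-15-norlabd-7-en-9β-yl carbonate, C11 chain 9α | CC(C)(C)[Si](C)(C)OC[C@H](C)CC[C@]1(OC(=O)OC)C(C)=CC[C@H]2C(C)(C)CCC[C@]12C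
F7 | step 11 | (13R)-14-(tert-butyldimethylsilyloxy)-2-(phenylsulfonyl)-15-norlabd-8-en-7-one, C2 epimers | CC(C)(C)[Si](C)(C)OC[C@H](C)CCC1=C(C)C(=O)C[C@H]2C(C)(C)CC(S(=O)(=O)c3ccccc3)C[C@]12C
F8 | step 11 | (13R)-14-(tert-butyldimethylsilyloxy)-15-norlabd-7-en-7-yl trifluoromethanesulfonate | CC(C)(C)[Si](C)(C)OC[C@H](C)CC[C@H]1C(C)=C(OS(=O)(=O)C(F)(F)F)C[C@H]2C(C)(C)CCC[C@]12C
F9 | step 15 | (13R)-7α,8α-epoxy-15-norlabdan-14-yl 2-methylpropanoate | CC(C)C(=O)OC[C@H](C)CC[C@H]1[C@]3(C)O[C@@H]3C[C@H]2C(C)(C)CCC[C@]12C
F10 | step 15 | (13R)-7α-hydroxy-15-norlabd-8(17)-en-14-yl 2-methylpropanoate | CC(C)C(=O)OC[C@H](C)CC[C@H]1C(=C)[C@H](O)C[C@H]2C(C)(C)CCC[C@]12C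
F11 | step 15 | (13R)-17-bromo-15-norlabd-7-en-14-yl 2-methylpropanoate | CC(C)C(=O)OC[C@H](C)CC[C@H]1C(CBr)=CC[C@H]2C(C)(C)CCC[C@]12C
A1 | alternative 1 | (2R,3R)-2-[(2E)-4-(tert-butyldimethylsilyloxy)-3-methylbut-2-en-1-yl]-3-methyl-3-(4-methylpent-3-en-1-yl)cyclohexan-1-one | CC(C)(C)[Si](C)(C)OC/C(C)=C/C[C@H]1C(=O)CCC[C@]1(C)CCC=C(C)C
A2 | alternative 2 | (13R)-15-norlabd-7-en-14-ol | OC[C@H](C)CC[C@H]1C(C)=CC[C@H]2C(C)(C)CCC[C@]12C
A3 | alternative 3 | (4S)-4-benzyl-3-acyloxazolidin-2-one whose acyl group is the C11 carbonyl on C9 of a trans-fused 4,4,10-trimethyldecal-6-ene carrying CH2OSi(CH3)2C(CH3)3 (C17) on C8 | O=C(N3[C@@H](Cc4ccccc4)COC3=O)[C@H]1[C@@H](CO[Si](C)(C)C(C)(C)C)C=C[C@H]2C(C)(C)CCC[C@]12C
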